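**Retrosynthetic overview**

1. Target 16 comes from the ketal-protected dimethoxy lactone 14 by two unmasking steps: dioxolane hydrolysis, then chelation-directed BCl3 cleavage of the C8 methyl ether.
2. Feature: C1 is a one-carbon carbonyl unit bonded only to O2 and to C8a of ring A. Taking it out as CO leaves a 3,5-dimethoxyphenyl ring whose two positions ortho to the side chain are symmetry-equivalent and para to a methoxy group, so iodine goes onto the future C8a by plain electrophilic substitution.
3. Key disconnection: C8a–C1 and C1–O2, made together by palladium-catalysed CO insertion and lactonisation of iodo carbinol 12. Ring B is the only ring formed; ring A is bought.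
4. 12 comes from NIS iodination of carbinol 11. 11 comes from the C4–C4a disconnection: 3,5-dimethoxyphenyl Grignard reagent plus (R)-epoxide 8, whose C3 stereocentre is set by hydrolytic kinetic resolution.
5. Epoxide 8 derives from tridec-12-en-6-one 5 (Weinreb ketone synthesis from hexanoyl chloride and 7-bromohept-1-ene), with the ketone masked as a dioxolane.

Key step: step 8

Remark on the chemistry: isochroman-1-one numbering is used (C1 carbonyl, O2, C3, C4, C4a, C5–C8, C8a; ring A is the benzene ring, ring B the lactone ring). The target SMILES reads R at C3, and every intermediate is drawn to match.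

**Route**

Step 1
Reactants: 1 hexanoyl chloride
Product: 2 N-methoxy-N-methylhexanamide
Conditions: MeNH(OMe)·HCl (1.1 equiv), K2CO3 (2.5 equiv), CH2Cl2/H2O, 0 °C → rt
Reagents that add atoms: N,O-dimethylhydroxylamine hydrochloride, CNOC.Cl
Why: Schotten–Baumann N-acylation of the hydroxylamine by the acid chloride is fast in the two-phase mixture while the aqueous carbonate takes up HCl, giving the Weinreb amide cleanly.

Step 2
Reactants: 2 N-methoxy-N-methylhexanamide; 3 7-bromohept-1-ene
Product: 5 tridec-12-en-6-one, via hept-6-en-1-ylmagnesium bromide 4 (not isolated)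
Conditions: 3, Mg, THF, 40 °C; then 2, THF, 0 °C → rt; 1 M HCl
Reagents that add atoms: none
Why: Weinreb ketone synthesis, in which the primary alkyl Grignard reagent adds once to give a magnesium-chelated tetrahedral adduct that releases the ketone only on acidic work-up, so no tertiary alcohol should form, and the alkene is too far from the C–Mg carbon for significant cyclisation.

Step 3
Reactants: 5 tridec-12-en-6-one
Product: 6 2-(hept-6-en-1-yl)-2-pentyl-1,3-dioxolane
Conditions: HOCH2CH2OH (3 equiv), p-TsOH·H2O (2 mol %), toluene, reflux, Dean–Stark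
Reagents that add atoms: ethylene glycol, OCCO
Why: Acid-catalysed ketalisation driven by azeotropic removal of water masks the ketone against the aryl Grignard reagent of step 6, and the isolated terminal alkene is inert to catalytic sulfonic acid.

Step 4
Reactants: 6 2-(hept-6-en-1-yl)-2-pentyl-1,3-dioxolane
Product: 7 rac-2-[5-(2-pentyl-1,3-dioxolan-2-yl)pentyl]oxirane
Conditions: mCPBA (1.3 equiv), NaHCO3, CH2Cl2, 0 °C → rt
Reagents that add atoms: mCPBA (3-chloroperoxybenzoic acid), OOC(=O)c1cccc(Cl)c1
Why: Prilezhaev epoxidation transfers oxygen to the monosubstituted alkene in a concerted step, the bicarbonate buffer protects the dioxolane from the carboxylic acid formed, and the new stereocentre is formed racemic and resolved in step 5.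

Step 5
Reactants: 7 rac-2-[5-(2-pentyl-1,3-dioxolan-2-yl)pentyl]oxirane
Product: 8 (R)-2-[5-(2-pentyl-1,3-dioxolan-2-yl)pentyl]oxirane
Conditions: (R,R)-(salen)Co(OAc) (0.5 mol %; salen = N,N′-bis(3,5-di-tert-butylsalicylidene)cyclohexane-1,2-diaminato, trivalent cobalt), H2O (0.55 equiv), THF, 0 °C → rt; chromatography
Reagents that add atoms: none
Why: Jacobsen hydrolytic kinetic resolution, in which the (R,R)-cobalt salen catalyst hydrolyses the (S)-epoxide selectively at its terminal carbon, so the unreacted (R)-epoxide that carries the future C3 configuration should be recovered in high enantiomeric purity and separated from the polar diol.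

Step 6
Reactants: 8 (R)-2-[5-(2-pentyl-1,3-dioxolan-2-yl)pentyl]oxirane; 9 1-bromo-3,5-dimethoxybenzene
Product: 11 (R)-1-(3,5-dimethoxyphenyl)-7-(2-pentyl-1,3-dioxolan-2-yl)heptan-2-ol, via 3,5-dimethoxyphenylmagnesium bromide 10 (not isolated)
Conditions: 9, Mg, THF, reflux; then CuI (10 mol %), 8, THF, −30 → 0 °C; aq NH4Cl
Reagents that add atoms: none
Why: Copper-catalysed ring opening of a terminal epoxide by an aryl Grignard reagent (CuI, monovalent copper) is an SN2 attack at the unsubstituted carbon, so the C4–C4a bond forms while the C–O stereocentre is untouched and stays R.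

Step 7
Reactants: 11 (R)-1-(3,5-dimethoxyphenyl)-7-(2-pentyl-1,3-dioxolan-2-yl)heptan-2-ol
Product: 12 (R)-1-(2-iodo-3,5-dimethoxyphenyl)-7-(2-pentyl-1,3-dioxolan-2-yl)heptan-2-ol
Conditions: NIS (1.05 equiv), MeCN, 0 °C → rt, dark
Reagents that add atoms: N-iodosuccinimide, O=C1CCC(=O)N1I
Why: Electrophilic aromatic iodination of the electron-rich resorcinol dimethyl ether should go to one of the two equivalent positions ortho to the side chain and para to a methoxy group, the position between the two methoxy groups being more hindered, and no acid is added so the ketal survives.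

Step 8
Reactants: 12 (R)-1-(2-iodo-3,5-dimethoxyphenyl)-7-(2-pentyl-1,3-dioxolan-2-yl)heptan-2-ol; 13 carbon monoxide
Product: 14 (3R)-6,8-dimethoxy-3-[5-(2-pentyl-1,3-dioxolan-2-yl)pentyl]isochroman-1-one
Conditions: Pd(OAc)2 (5 mol %), Xantphos (7.5 mol %), CO (1 atm), K2CO3 (2 equiv), 1,4-dioxane (0.05 M), 90 °C
Reagents that add atoms: carbon monoxide, [C-]#[O+]
Why: Pd(OAc)2 and Xantphos are reduced in the flask to zerovalent palladium, which inserts into the C8a–I bond to give an arylpalladium iodide (divalent palladium); CO then coordinates and migrates into the Pd–aryl bond, and the C3 oxygen, deprotonated by K2CO3, attacks the aroyl carbon so that the lactone is expelled and zerovalent palladium returns to the cycle. The closest known reaction type is the palladium-catalysed intramolecular alkoxycarbonylation of ortho-halophenethyl alcohols to isochroman-1-ones. Ring B (C1, O2, C3, C4, C4a, C8a) closes in a 6-exo-trig acyl substitution, the C8a–C1 and C1–O2 bonds being made in the same operation. No stereocentre is created; the C3–O bond is never broken, so the R configuration from the resolved epoxide is carried through unchanged. The step needs chemoselectivity for CO insertion and acyl capture over hydrodeiodination, direct aryl–oxygen coupling and oxidation of the carbinol by beta-hydride elimination; the CO atmosphere, the wide bite angle of Xantphos and the six-atom reach from the hydroxyl oxygen to the acyl carbon secure it, and the regiochemistry is fixed by the position of the iodine. The dioxolane and both aryl methyl ethers are inert to the mild carbonate base.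

Step 9
Reactants: 14 (3R)-6,8-dimethoxy-3-[5-(2-pentyl-1,3-dioxolan-2-yl)pentyl]isochroman-1-one
Product: 15 (3R)-6,8-dimethoxy-3-(6-oxoundecyl)isochroman-1-one
Conditions: 2 M HCl, THF, rt
Reagents that add atoms: water, O
Why: Acid-catalysed ketal hydrolysis through the oxocarbenium ion frees the dialkyl ketone, while the lactone and the aryl methyl ethers are stable to dilute aqueous acid at room temperature.

Step 10
Reactants: 15 (3R)-6,8-dimethoxy-3-(6-oxoundecyl)isochroman-1-one
Product: 16 (3R)-8-hydroxy-6-methoxy-3-(6-oxoundecyl)isochroman-1-one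
Conditions: BCl3 (1 M in CH2Cl2, 3 equiv), CH2Cl2, −78 → 0 °C; then H2O
Reagents that add atoms: none
Why: Chelation-controlled Lewis acid ether cleavage, in which BCl3 is held between the C1 carbonyl oxygen and the neighbouring C8 methoxy oxygen in a six-membered chelate, so chloride should remove only that methyl group and leave the C6 ether, the lactone and the ketone.

**Compound list**

1 | hexanoyl chloride | CCCCCC(=O)Cl | starting material
2 | N-methoxy-N-methylhexanamide | CCCCCC(=O)N(C)OC | intermediate
3 | 7-bromohept-1-ene | C=CCCCCCBr | starting material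
4 | hept-6-en-1-ylmagnesium bromide | C=CCCCCC[Mg]Br | intermediate (not isolated)
5 | tridec-12-en-6-one | CCCCCC(=O)CCCCCC=C | intermediate
6 | 2-(hept-6-en-1-yl)-2-pentyl-1,3-dioxolane | CCCCCC1(CCCCCC=C)OCCO1 | intermediate
7 | rac-2-[5-(2-pentyl-1,3-dioxolan-2-yl)pentyl]oxirane | CCCCCC1(OCCO1)CCCCCC2CO2 | intermediate
8 | (R)-2-[5-(2-pentyl-1,3-dioxolan-2-yl)pentyl]oxirane | CCCCCC1(OCCO1)CCCCC[C@@H]2CO2 | intermediate
9 | 1-bromo-3,5-dimethoxybenzene | COc1cc(Br)cc(OC)c1 | starting material
10 | 3,5-dimethoxyphenylmagnesium bromide | COc1cc([Mg]Br)cc(OC)c1 | intermediate (not isolated)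
11 | (R)-1-(3,5-dimethoxyphenyl)-7-(2-pentyl-1,3-dioxolan-2-yl)heptan-2-ol | CCCCCC1(OCCO1)CCCCC[C@@H](O)Cc1cc(OC)cc(OC)c1 | intermediate
12 | (R)-1-(2-iodo-3,5-dimethoxyphenyl)-7-(2-pentyl-1,3-dioxolan-2-yl)heptan-2-ol | CCCCCC1(OCCO1)CCCCC[C@@H](O)Cc1cc(OC)cc(OC)c1I | intermediate
13 | carbon monoxide | [C-]#[O+] | starting material
14 | (3R)-6,8-dimethoxy-3-[5-(2-pentyl-1,3-dioxolan-2-yl)pentyl]isochroman-1-one | CCCCCC1(OCCO1)CCCCC[C@@H]1Cc2cc(OC)cc(OC)c2C(=O)O1 | intermediate
15 | (3R)-6,8-dimethoxy-3-(6-oxoundecyl)isochroman-1-one | CCCCCC(=O)CCCCC[C@@H]1Cc2cc(OC)cc(OC)c2C(=O)O1 | intermediate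
16 | (3R)-8-hydroxy-6-methoxy-3-(6-oxoundecyl)isochroman-1-one | CCCCCC(=O)CCCCC[C@@H]1Cc2cc(OC)cc(O)c2C(=O)O1 | target

**Step count and risks**

Total step count: 10. Longest linear sequence: 10 steps, from hexanoyl chloride 1 to target 16. Compounds 3 and 9 enter as Grignard reagents made in the flask in steps 2 and 6.

Steps most likely to fail:

Step 8 (key step). The C–I bond may be reduced instead of carbonylated. The carbinol may be oxidised by beta-hydride elimination from a palladium alkoxide. Oxidative addition at the doubly ortho-substituted carbon may be slow enough for the catalyst to decompose under CO. Fallback, setting out from 12: treat 12 with n-BuLi (2.2 equiv, THF, −78 °C) to form the lithium alkoxide and then exchange iodine for lithium at C8a, and trap the aryllithium with CO2. Careful acidification with citric acid should give the hydroxy acid 2-[(2R)-2-hydroxy-7-(2-pentyl-1,3-dioxolan-2-yl)heptyl]-4,6-dimethoxybenzoic acid F1. This is closed to the six-membered lactone with EDC·HCl and DMAP in CH2Cl2. The fallback returns to the route at 14 and replaces the catalytic CO insertion by a stoichiometric organolithium carboxylation with the same C8a–C1 and C1–O2 bonds.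

Step 7. Iodination may occur partly at the position between the two methoxy groups, or a second iodine may be introduced; either would be hard to separate. Fallback, setting out from 11: the hydroxyl is turned into its methoxymethyl ether with MOMCl and iPr2NEt, giving 2-[(6R)-7-(3,5-dimethoxyphenyl)-6-(methoxymethoxy)heptyl]-2-pentyl-1,3-dioxolane F2. TMSOTf in CH2Cl2 at 0 °C ionises the acetal, and the tethered oxocarbenium ion can only reach a ring carbon ortho to the side chain (oxa-Pictet–Spengler cyclisation), giving (3R)-6,8-dimethoxy-3-[5-(2-pentyl-1,3-dioxolan-2-yl)pentyl]isochroman F3. Work-up with aqueous HCl removes the ketal to give 11-[(3R)-6,8-dimethoxyisochroman-3-yl]undecan-6-one F4. Oxidation of the C1 methylene, which is both benzylic and next to oxygen, with pyridinium chlorochromate [C5H5NH][CrO3Cl] in CH2Cl2 at reflux gives the lactone. The fallback returns to the route at 15, so steps 8 and 9 are no longer needed; C1 is still brought in as a single carbon between O2 and C8a, but by a tether that fixes the position.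

Step 10. Selectivity between the two aryl methyl ethers may be lost, or cleavage may stall because BCl3 is tied up by the ketone. Fallback, setting out from 15: excess BBr3 (CH2Cl2, −78 °C → rt) cleaves both ethers to (3R)-6,8-dihydroxy-3-(6-oxoundecyl)isochroman-1-one F5. One equivalent of MeI with K2CO3 in acetone then methylates the free C6 hydroxyl, because the C8 hydroxyl is held in a hydrogen bond to the lactone carbonyl and is less nucleophilic. The fallback returns to the route at 16.

**Further compounds**

F1 | step 8 | 2-[(2R)-2-hydroxy-7-(2-pentyl-1,3-dioxolan-2-yl)heptyl]-4,6-dimethoxybenzoic acid | CCCCCC1(OCCO1)CCCCC[C@@H](O)Cc1cc(OC)cc(OC)c1C(=O)O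
F2 | step 7 | 2-[(6R)-7-(3,5-dimethoxyphenyl)-6-(methoxymethoxy)heptyl]-2-pentyl-1,3-dioxolane | CCCCCC1(OCCO1)CCCCC[C@@H](OCOC)Cc1cc(OC)cc(OC)c1
F3 | step 7 | (3R)-6,8-dimethoxy-3-[5-(2-pentyl-1,3-dioxolan-2-yl)pentyl]isochroman | CCCCCC1(OCCO1)CCCCC[C@@H]1Cc2cc(OC)cc(OC)c2CO1
F4 | step 7 | 11-[(3R)-6,8-dimethoxyisochroman-3-yl]undecan-6-one | CCCCCC(=O)CCCCC[C@@H]1Cc2cc(OC)cc(OC)c2CO1
F5 | step 10 | (3R)-6,8-dihydroxy-3-(6-oxoundecyl)isochroman-1-one | CCCCCC(=O)CCCCC[C@@H]1Cc2cc(O)cc(O)c2C(=O)O1
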